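**Assumptions (remarks on the chemistry)**

- Gardenin A has no stereogenic centre, axis or double-bond isomerism, so the requirement of a single enantiomer is met by the constitution alone and no step has to control configuration.
- 5-Ethynyl-1,2,3-trimethoxybenzene (5) is taken to be a catalogue compound.
- Flavone numbering is used for the target (O1, C2, C3, C4, C4a, C5–C8, C8a; B ring C1'–C6').

## Structural features

Gardenin A is a 2-aryl-4H-chromen-4-one: a benzo ring (A) fused through C4a–C8a to a γ-pyrone (C), which carries a 3,4,5-trimethoxyphenyl ring (B) at C2. Ring A is hexasubstituted and pentaoxygenated: O1 at C8a, methoxy groups at C8, C7 and C6, a free hydroxyl at C5, and the carbonyl carbon C4 on C4a. There is no stereocentre, so the difficulty is constitutional. The first problem is the C4a–C4 bond, which sits at the most crowded ring carbon, between two oxygen-bearing carbons; the second is that exactly one of the five ring-A oxygens must end as a free OH (C5, peri to C4=O and hydrogen-bonded to it) while three others are methyl ethers. The electron-rich rings are prone to oxidation and oxidative demethylation, and the γ-pyrone opens in strong aqueous base. The first feature that the key step exploits is that C4 is a carbonyl carbon lying between an aryl carbon (C4a) and an alkene carbon (C3), which is the signature of carbon monoxide inserted between an aryl halide and an alkyne. The second is a local mirror plane of ring A through C4a and C7, which relates O1/C8a to HO/C5 and C8-OMe to C6-OMe. Ring A can therefore come from a C2v-symmetric 2-iodoresorcinol in which the two OH groups need not be told apart.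

## Logic of the disconnections

**8 ⇒ 4 + 5 + carbon monoxide.** The bonds cut are C4a–C4, C4–C3 and O1–C2, which is the whole pyranone ring. In one sentence: a palladium-catalysed three-component carbonylative annulation of 4, carbon monoxide and 5 builds ring C of 8 in a single operation. The cut is made here because C4 can be supplied as CO between the C–I carbon of 4 and the terminal carbon of 5, and O1–C2 then follows from conjugate addition of a phenol to the resulting ynone 6 (through the amine adduct 7). The gain is that a C21 bicyclic core falls into a C9 arene, a C11 alkyne and a C1 unit. Because 4 has a mirror plane through its C–I carbon, either OH may close the ring and the other becomes the C5 hydroxyl, so no protecting group and no late selective demethylation are needed. The demands on the forward step are that CO insertion outruns direct alkynylation and that the closure is 6-endo, not 5-exo.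

**4 ⇒ 3.** The bond cut is C–I at the carbon that becomes C4a. That carbon is the only ring C–H of 3 and lies ortho to both hydroxyls, so regiochemistry is not in question. The forward step must be an electrophilic iodination mild enough not to oxidise a pentaoxygenated ring.

**3 ⇒ 2.** The bonds cut are the two C–OH bonds (the future O1–C8a and O–C5). These oxygens are meta to each other, a relationship that phenol oxidation chemistry does not deliver but that two halogens placed by electrophilic substitution do. Symmetry allows both to be installed in one operation. The forward step must be a two-fold C–O coupling with hydroxide on an electron-rich, ortho-substituted dibromide.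

**2 ⇒ 1.** The bonds cut are the two C–Br bonds. The innate selectivity of 1 places electrophiles at C4 and C6 and leaves C5 as the single C–H that later carries iodine. The gain is a cheap symmetric starting material. The forward step needs the second bromine to enter C6 and not C5.

## Other disconnections considered

**Alternative 1:** the first that comes to mind, cutting C2–C3 and O1–C2.
- Forward: Claisen–Schmidt condensation of 1-(2-hydroxy-3,4,5,6-tetramethoxyphenyl)ethan-1-one A1 with 3,4,5-trimethoxybenzaldehyde A2 gives chalcone A3. Oxidative cyclisation of A3 (I2/DMSO) gives the heptamethoxyflavone A4. Chelation-directed 5-O-demethylation of A4 with a boron or aluminium halide finishes the route.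
- Ground for preferring the chosen plan: the key step of this route forms the easy bond (C2–C3) and leaves the hard C4a–C4 bond inside A1, which is not a simple catalogue compound and must itself be built over several steps from a pentaoxygenated benzene; only A2 is a cheap component. The free C5 hydroxyl appears only at the end, by discriminating one of the seven methoxy groups of A4. The chosen plan is shorter and delivers that hydroxyl by symmetry.

**Alternative 2:** de novo construction of ring A, cutting C4a–C5 and C8–C8a.
- Forward: bromine–lithium exchange on 5-bromo-2-(3,4,5-trimethoxyphenyl)-4H-pyran-4-one A6 and addition of the C-lithiated pyranone to dimethyl squarate A5 gives the 4-hydroxycyclobutenone A7. Thermolysis of A7 (4π ring opening to a vinylketene, 6π closure onto the pyranone C5=C6 bond, tautomerisation) gives the 5,8-dihydroxy-6,7-dimethoxyflavone A8. Methylation of the non-chelated C8 hydroxyl of A8 completes the target.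
- Ground: C-metalated γ-pyrones are liable to ring opening and self-addition, and A5 offers the nucleophile a vinylogous ester as well as its ketone carbonyls. The electrocyclisation of A7 would have to engage a pyranone double bond for which no mechanistic guarantee can be given. A6 must also be prepared and A8 still needs a selective methylation, so the route is longer. The chosen plan rests on a well-understood catalytic cycle.

**Alternative 3:** late-stage C–H oxidation, cutting the C5–O bond.
- Forward: carbonyl-directed Ru(II)- or Pd(II)-catalysed C5–H hydroxylation of 6,7,8-trimethoxy-2-(3,4,5-trimethoxyphenyl)-4H-chromen-4-one A9.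
- Ground: the C5–H bond of A9 is flanked by C4a and the C6 methoxy group, so cyclometalation is sterically disfavoured. The oxidants such reactions need (hypervalent iodine or persulfate in acidic media) are expected to attack the two trimethoxyarene rings by oxidative demethylation. A9 would still have to be made by the chalcone sequence, so the key step adds only one oxygen atom at the cost of a longer route.

Key step: step 4

## Route

Step 1
Reactants: 1 1,2,3-trimethoxybenzene
Product: 2 1,5-dibromo-2,3,4-trimethoxybenzene
Conditions: NBS (2.2 equiv), MeCN, rt → 50 °C
Reagents that add atoms: N-bromosuccinimide (NBS), O=C1CCC(=O)N1Br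
Why: Two-fold electrophilic aromatic bromination; the first bromine enters C4 (ortho to the C3 and para to the C1 methoxy group), and the second enters C6, which is ortho to the still coplanar C1 methoxy group and para to the C3 methoxy group, whereas C5 is activated only by the twisted C2 methoxy group and lies next to bromine.

Step 2
Reactants: 2 1,5-dibromo-2,3,4-trimethoxybenzene
Product: 3 4,5,6-trimethoxybenzene-1,3-diol
Conditions: Pd2(dba)3 (2 mol %), tBuXPhos (8 mol %), KOH (6 equiv), 1,4-dioxane/H2O (1:1), 100 °C, Ar; then 2 M HCl, 0 °C
Reagents that add atoms: potassium hydroxide, [K+].[OH-]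
Why: Palladium-catalysed hydroxylation of aryl bromides with hydroxide (Buchwald-type C–O coupling: oxidative addition, bromide/hydroxide exchange, C–O reductive elimination from the bulky biarylphosphine complex); the second C–Br bond is meta to the first-formed phenoxide and is therefore not deactivated by conjugation, and the air-sensitive product should be acidified and handled under argon.

Step 3
Reactants: 3 4,5,6-trimethoxybenzene-1,3-diol
Product: 4 2-iodo-4,5,6-trimethoxybenzene-1,3-diol
Conditions: I2 (1.05 equiv), NaHCO3 (1.1 equiv), THF/H2O (1:1), 0 °C, dark
Reagents that add atoms: iodine, II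
Why: Electrophilic aromatic iodination under the buffered conditions used for the 2-iodination of resorcinol; C2 is the only ring C–H and is ortho to both hydroxyl groups, so a single regioisomer is possible.

Step 4
Reactants: 4 2-iodo-4,5,6-trimethoxybenzene-1,3-diol; 5 5-ethynyl-1,2,3-trimethoxybenzene
Product: 8 gardenin A [5-hydroxy-6,7,8-trimethoxy-2-(3,4,5-trimethoxyphenyl)-4H-chromen-4-one], via ynone 6 (not isolated), via enaminone 7 (not isolated)
Conditions: PdCl2(dppf) (5 mol %), CO (20 bar), Et2NH (solvent), 120 °C, autoclave
Reagents that add atoms: carbon monoxide, [C-]#[O+]
Why: Pd(0) inserts into the C–I bond of 4, CO inserts to give an aroyl–Pd(II) species, and amine-assisted transfer of the acetylide of 5 followed by reductive elimination gives ynone 6 (C4a–C4 and C4–C3 formed). Diethylamine then adds to the β-carbon of 6 to give the vinylogous amide 7, and a phenolic OH displaces the amine at that carbon by intramolecular addition–elimination, forming O1–C2 and returning Et2NH. The closest known reaction type is the palladium-catalysed carbonylative coupling–annulation of o-iodophenols with terminal arylacetylenes in a secondary amine, an established flavone synthesis applied here to a 2-iodoresorcinol. The pyranone closes in the 6-endo mode (6-endo-dig with respect to 6, realised as addition–elimination on 7); the 5-exo closure to an aurone would need attack at the α-carbon, which in 7 is the nucleophilic and not the electrophilic position. No stereocentre is formed. Carbonylative coupling must beat direct Sonogashira coupling and alkyne carbopalladation (the coumarin pathway); this is secured by CO pressure, the absence of copper, the high migratory aptitude of the electron-rich, doubly ortho-substituted aryl group, and the terminal alkyne/amine pair that favours acetylide transfer to the acyl–palladium species. Which hydroxyl closes the ring is of no consequence, because the two OH groups of 4, 6 and 7 are related by the mirror plane through the former C–I carbon; the one that does not close is necessarily the C5 hydroxyl, which ends hydrogen-bonded to C4=O.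

## Compound list

1 | 1,2,3-trimethoxybenzene | COc1cccc(OC)c1OC | starting material
2 | 1,5-dibromo-2,3,4-trimethoxybenzene | COc1c(Br)cc(Br)c(OC)c1OC | intermediate
3 | 4,5,6-trimethoxybenzene-1,3-diol | COc1c(O)cc(O)c(OC)c1OC | intermediate
4 | 2-iodo-4,5,6-trimethoxybenzene-1,3-diol | COc1c(O)c(I)c(O)c(OC)c1OC | intermediate
5 | 5-ethynyl-1,2,3-trimethoxybenzene | C#Cc1cc(OC)c(OC)c(OC)c1 | starting material
6 | 1-(2,6-dihydroxy-3,4,5-trimethoxyphenyl)-3-(3,4,5-trimethoxyphenyl)prop-2-yn-1-one | COc1cc(C#CC(=O)c2c(O)c(OC)c(OC)c(OC)c2O)cc(OC)c1OC | intermediate (not isolated)
7 | (E)-3-(diethylamino)-1-(2,6-dihydroxy-3,4,5-trimethoxyphenyl)-3-(3,4,5-trimethoxyphenyl)prop-2-en-1-one (drawn E; the push–pull double bond isomerises readily and either geometry cyclises) | CCN(CC)/C(=C/C(=O)c1c(O)c(OC)c(OC)c(OC)c1O)c1cc(OC)c(OC)c(OC)c1 | intermediate (not isolated)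
8 | gardenin A, 5-hydroxy-6,7,8-trimethoxy-2-(3,4,5-trimethoxyphenyl)-4H-chromen-4-one | COc1cc(-c2cc(=O)c3c(O)c(OC)c(OC)c(OC)c3o2)cc(OC)c1OC | target

## Step count and least certain steps

Total step count: 4. Longest linear sequence: 4 steps (1 → 2 → 3 → 4 → 8; 5 enters in step 4).

**Step 4 (key step).**
- What may go wrong: oxidative addition into the very electron-rich C–I bond, flanked by two phenoxide oxygens, may be slow. Hydrodeiodination back to the resorcinol, aminocarbonylation of the acyl–palladium species by diethylamine, or non-carbonylative coupling followed by 5-endo closure to a benzofuran could then take over.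
- Fallback (sets out from 3, bypasses 4, returns at 8): diol 3 is heated without solvent, or in diphenyl ether, at about 200–240 °C (conventional or microwave heating) with commercial ethyl 3-oxo-3-(3,4,5-trimethoxyphenyl)propanoate F1. Thermal loss of ethanol gives an aroylketene that C-acylates the single ring C–H of 3 to the 1,3-diketone 1-(2,6-dihydroxy-3,4,5-trimethoxyphenyl)-3-(3,4,5-trimethoxyphenyl)propane-1,3-dione F2. F2 cyclodehydrates in the same pot to 8 (Mentzer-type pyrone synthesis, established for phloroglucinol-type phenols). The same symmetry argument applies.
- Why this is held in reserve although it is one step shorter on paper: at these temperatures the partition between pyrone formation and Pechmann-type coumarin formation, and the survival of the oxidation-prone 3, cannot be secured by design.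

**Step 2.**
- What may go wrong: the reaction may stall after the first C–O coupling, because the mono-phenoxide is a poorer substrate for oxidative addition. Hydrodebromination, diaryl ether formation between product phenoxide and remaining bromide, and aerial oxidation of the electron-rich resorcinolate in hot alkali are further risks.
- Fallback (sets out from 2, returns at 3): two-fold Miyaura borylation of 2 (B2pin2, PdCl2(dppf), KOAc, 1,4-dioxane, 90 °C) gives 2,2'-(4,5,6-trimethoxy-1,3-phenylene)bis(4,4,5,5-tetramethyl-1,3,2-dioxaborolane) F3. Oxidation of both C–B bonds of F3 (30 % H2O2, NaOH, THF, 0 °C, then acidification) gives 3. The C–O bonds are then made by 1,2-boron-to-oxygen migration under cold, brief basic conditions in place of hot hydroxide coupling.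

**Step 3.**
- What may go wrong: the iodine electrophile may oxidise the pentaoxygenated ring (oxidative demethylation towards quinones) and not substitute it, and the iodination may reverse (protodeiodination) on acidic work-up or on storage in light.
- Fallback (sets out from 3, returns at 4): the two hydroxyls are protected (MOMCl, iPr2NEt, CH2Cl2) to give 1,2,3-trimethoxy-4,6-bis(methoxymethoxy)benzene F4. Directed ortho-lithiation of F4 between the two MOM ethers (n-BuLi, THF, 0 °C) and quenching with I2 at −78 °C gives 2-iodo-4,5,6-trimethoxy-1,3-bis(methoxymethoxy)benzene F5. Mild acid methanolysis of F5 (HCl, MeOH, 0 °C → rt) gives 4, best used directly in step 4. The C–I bond is then made from an aryllithium on a protected, oxidation-resistant ring.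

## Further compounds

F1 | step 4 | ethyl 3-oxo-3-(3,4,5-trimethoxyphenyl)propanoate (purchased reagent of the fallback) | CCOC(=O)CC(=O)c1cc(OC)c(OC)c(OC)c1
F2 | step 4 | 1-(2,6-dihydroxy-3,4,5-trimethoxyphenyl)-3-(3,4,5-trimethoxyphenyl)propane-1,3-dione | COc1cc(C(=O)CC(=O)c2c(O)c(OC)c(OC)c(OC)c2O)cc(OC)c1OC
F3 | step 2 | 2,2'-(4,5,6-trimethoxy-1,3-phenylene)bis(4,4,5,5-tetramethyl-1,3,2-dioxaborolane) | COc1c(B2OC(C)(C)C(C)(C)O2)cc(B2OC(C)(C)C(C)(C)O2)c(OC)c1OC
F4 | step 3 | 1,2,3-trimethoxy-4,6-bis(methoxymethoxy)benzene | COCOc1cc(OCOC)c(OC)c(OC)c1OC
F5 | step 3 | 2-iodo-4,5,6-trimethoxy-1,3-bis(methoxymethoxy)benzene | COCOc1c(I)c(OCOC)c(OC)c(OC)c1OC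
A1 | alternative 1 | 1-(2-hydroxy-3,4,5,6-tetramethoxyphenyl)ethan-1-one | CC(=O)c1c(O)c(OC)c(OC)c(OC)c1OC
A2 | alternative 1 | 3,4,5-trimethoxybenzaldehyde | O=Cc1cc(OC)c(OC)c(OC)c1
A3 | alternative 1 | (E)-1-(2-hydroxy-3,4,5,6-tetramethoxyphenyl)-3-(3,4,5-trimethoxyphenyl)prop-2-en-1-one | COc1cc(/C=C/C(=O)c2c(O)c(OC)c(OC)c(OC)c2OC)cc(OC)c1OC
A4 | alternative 1 | 5,6,7,8-tetramethoxy-2-(3,4,5-trimethoxyphenyl)-4H-chromen-4-one | COc1cc(-c2cc(=O)c3c(OC)c(OC)c(OC)c(OC)c3o2)cc(OC)c1OC
A5 | alternative 2 | dimethyl squarate (3,4-dimethoxycyclobut-3-ene-1,2-dione) | COC1=C(OC)C(=O)C1=O
A6 | alternative 2 | 5-bromo-2-(3,4,5-trimethoxyphenyl)-4H-pyran-4-one | COc1cc(-c2cc(=O)c(Br)co2)cc(OC)c1OC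
A7 | alternative 2 | 4-hydroxy-2,3-dimethoxy-4-[4-oxo-6-(3,4,5-trimethoxyphenyl)-4H-pyran-3-yl]cyclobut-2-en-1-one (racemic) | COC1=C(OC)C(O)(c2coc(-c3cc(OC)c(OC)c(OC)c3)cc2=O)C1=O
A8 | alternative 2 | 5,8-dihydroxy-6,7-dimethoxy-2-(3,4,5-trimethoxyphenyl)-4H-chromen-4-one | COc1cc(-c2cc(=O)c3c(O)c(OC)c(OC)c(O)c3o2)cc(OC)c1OC
A9 | alternative 3 | 6,7,8-trimethoxy-2-(3,4,5-trimethoxyphenyl)-4H-chromen-4-one | COc1cc(-c2cc(=O)c3cc(OC)c(OC)c(OC)c3o2)cc(OC)c1OC
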